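**Retrosynthetic overview**
1. Target 22 (18-membered ring) comes from a one-atom ring contraction: nitrogen deletion from the 19-membered macrocyclic dibenzylamine 19 (ring A–CH2–NH–CH2–ring D becomes ring A–CH2–CH2–ring D).
2. Amine 19 comes from macrocyclic imine closure and reduction of the amino aldehyde freed from 16.
3. Compound 16 comes from a B-alkyl Suzuki–Miyaura coupling (ring B–CH2CH2–ring C bridge) of aryl iodide 8 (rings A and B) with vinylphenol 14 (rings C and D).
4. Compound 8 comes from hydroquinone by methylation, ortho-formylation and a new oxa-Michael/aromatisation of 3-iodophenol on a formyl quinone monoketal. Compound 14 comes from catechol and 1-chloro-4-iodobenzene by O-arylation, aminomethylation, iodination and vinylation.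
5. Ring order: all four benzene rings are bought; the only ring made is the macrocycle, closed in step 9 and contracted in step 10.

Assumption: the SMILES has no stereocentre and specifies no fixed axis or plane, so the target is treated as one achiral, conformationally mobile compound and no stereocentre has to be set.

**Step 1**
Reactants: 1 hydroquinone
Product: 2 4-methoxyphenol
Conditions: MeI (1.0 equiv), K2CO3, acetone, reflux, N2; hydroquinone 3 equiv (excess recovered)
Reagents that add atoms: iodomethane, CI
Why: Williamson O-methylation, in which the threefold excess of hydroquinone keeps dimethylation low.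

**Step 2**
Reactants: 2 4-methoxyphenol
Product: 4 2-hydroxy-5-methoxybenzaldehyde, via salicyl alcohol 3 (not isolated)
Conditions: MgCl2 (1.5 equiv), Et3N (3.75 equiv), (CH2O)n, MeCN, reflux; 1 M HCl work-up
Reagents that add atoms: paraformaldehyde (as formaldehyde), C=O
Why: Magnesium-phenoxide-directed ortho-formylation (Casnati–Skattebøl reaction), in which a second formaldehyde oxidises salicyl alcohol 3 by hydride transfer and the two ortho positions of 2 are equivalent.

**Step 3**
Reactants: 4 2-hydroxy-5-methoxybenzaldehyde (1.3 equiv); 5 3-iodophenol (1.0 equiv)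
Product: 8 6-hydroxy-2-(3-iodophenoxy)-3-methoxybenzaldehyde, via quinone monoketal 6 (not isolated), via Michael adduct 7 (not isolated)
Conditions: PhI(OAc)2 (1.05 equiv on 4), MeOH, 0 °C; evaporate; 5, K2CO3 (3 equiv), MeCN, 0 °C to rt; then CF3CO2H (6 equiv), 0 °C to rt
Reagents that add atoms: methanol, CO (gives the second methoxy group of ketal 6; one of the two methoxy groups is kept in 8)
Why: Proposed new method: the trivalent iodine reagent oxidises 4 in methanol to the 2-formyl quinone monoketal 6, whose formyl-bearing C=C is an alkylidene-1,3-dicarbonyl acceptor, so the phenoxide of 5 adds at the one carbon that is β to both carbonyls (next to the ketal carbon) to give the stabilised β-dicarbonyl enolate 7, and acid then ionises the ketal so that loss of methanol and tautomerisation rearomatise irreversibly with the aryloxy group between CHO and OMe; the closest known reaction type is conjugate addition of carbon nucleophiles to quinone monoketals followed by acid-induced loss of methanol to 3-substituted 4-methoxyphenols, which has not been shown for phenol oxygen nucleophiles or for a formyl-activated monoketal.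

**Step 4**
Reactants: 9 catechol (3 equiv); 10 1-chloro-4-iodobenzene
Product: 11 2-(4-chlorophenoxy)phenol
Conditions: CuI (10 mol%), picolinic acid (20 mol%), K3PO4 (2 equiv), DMSO, 90 °C, N2
Reagents that add atoms: none
Why: Ullmann-type copper-catalysed O-arylation, in which the C–I bond reacts and the C–Cl bond does not, and excess catechol favours mono-arylation.

**Step 5**
Reactants: 11 2-(4-chlorophenoxy)phenol
Product: 12 tert-butyl N-[4-(2-hydroxyphenoxy)benzyl]carbamate
Conditions: BocNHCH2BF3K (1.2 equiv), Pd(OAc)2 (5 mol%), XPhos (10 mol%), K2CO3 (3 equiv), toluene/H2O 4:1, 85 °C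
Reagents that add atoms: potassium (tert-butoxycarbonylaminomethyl)trifluoroborate, CC(C)(C)OC(=O)NC[B-](F)(F)F.[K+]
Why: Suzuki–Miyaura aminomethylation of the only aryl halide, with the free phenol carried as its phenoxide.

**Step 6**
Reactants: 12 tert-butyl N-[4-(2-hydroxyphenoxy)benzyl]carbamate
Product: 13 tert-butyl N-[4-(2-hydroxy-5-iodophenoxy)benzyl]carbamate
Conditions: N-iodosuccinimide (1.05 equiv), TsOH·H2O (5 mol%), MeCN, 0 °C
Reagents that add atoms: N-iodosuccinimide, O=C1CCC(=O)N1I
Why: Electrophilic aromatic iodination directed para to the free phenol OH, the phenol ring being far more activated than ring D or the carbamate.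

**Step 7**
Reactants: 13 tert-butyl N-[4-(2-hydroxy-5-iodophenoxy)benzyl]carbamate
Product: 14 tert-butyl N-[4-(5-ethenyl-2-hydroxyphenoxy)benzyl]carbamate
Conditions: CH2=CHBF3K (1.3 equiv), PdCl2(dppf) (3 mol%), K2CO3 (3 equiv), THF/H2O 9:1, 70 °C, BHT; used at once
Reagents that add atoms: potassium vinyltrifluoroborate, C=C[B-](F)(F)F.[K+]
Why: Suzuki–Miyaura vinylation of the single C–I bond, the 4-vinylphenol being handled cold with inhibitor like other 2-alkoxy-4-vinylphenols.

**Step 8**
Reactants: 14 tert-butyl N-[4-(5-ethenyl-2-hydroxyphenoxy)benzyl]carbamate; 8 6-hydroxy-2-(3-iodophenoxy)-3-methoxybenzaldehyde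
Product: 16 tert-butyl N-[4-(5-{2-[3-(2-formyl-3-hydroxy-6-methoxyphenoxy)phenyl]ethyl}-2-hydroxyphenoxy)benzyl]carbamate, via alkylborane 15 (not isolated)
Conditions: 9-BBN (2.4 equiv), THF, 0 °C to rt; then 3 M aq K3PO4; 8 (1.0 equiv), PdCl2(dppf) (5 mol%), DMF, 50 °C
Reagents that add atoms: 9-borabicyclo[3.3.1]nonane, B1C2CCCC1CCC2 (its boron unit stays only in intermediate 15)
Why: Anti-Markovnikov hydroboration then B-alkyl Suzuki–Miyaura coupling, in which the aqueous base destroys residual B–H before the aldehyde-bearing iodide 8 is added, so the salicylaldehyde survives as its phenoxide.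

**Step 9**
Reactants: 16 (Boc-amino aldehyde from step 8)
Product: 19 macrocyclic secondary amine (19-membered ring; ring A–CH2–NH–CH2–ring D in place of the ring A–CH2–CH2–ring D bridge of the target), via amino aldehyde 17 (not isolated), via macrocyclic imine 18 (not isolated)
Conditions: HCl (4 M in dioxane), CH2Cl2, 0 °C to rt; evaporate (17 is present as its hydrochloride); slow addition to Et3N (3 equiv), MeOH/CH2Cl2 4:1 (1 mM), 4 Å molecular sieves, rt; then NaBH4 (4 equiv), 0 °C
Reagents that add atoms: none
Why: Boc acidolysis followed by a macrocyclising reductive amination, in which the hydrogen-bonded salicylaldimine forms reversibly at high dilution (so oligomers can equilibrate to the 19-membered ring) and is then reduced by borohydride.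

**Step 10**
Reactants: 19 macrocyclic secondary amine
Product: 22 target CNP0179896.0, via N-aminated amine 20 (not isolated), via isodiazene 21 (not isolated)
Conditions: N-(benzyloxy)-N-(pivaloyloxy)-4-(trifluoromethyl)benzamide (1.5 equiv), THF (0.05 M), 45 °C, 24 h
Reagents that add atoms: N-(benzyloxy)-N-(pivaloyloxy)-4-(trifluoromethyl)benzamide, CC(C)(C)C(=O)ON(OCc1ccccc1)C(=O)c1ccc(cc1)C(F)(F)F (its atoms stay only in intermediates 20 and 21)
Why: Nitrogen deletion, a ring contraction by one atom known for open-chain dibenzylamines and smaller cyclic amines: the amine is N-aminated, loss of the ester gives isodiazene 21, and stepwise radical (not pericyclic) N2 extrusion leaves a tethered benzyl radical pair that recombines to the C–C bond of the 18-membered ring, with no stereocentre involved.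

**Compound list**
1 | hydroquinone | Oc1ccc(O)cc1 | starting material
2 | 4-methoxyphenol | COc1ccc(O)cc1 | intermediate
3 | 2-(hydroxymethyl)-4-methoxyphenol (salicyl alcohol, as magnesium salt in the flask) | COc1ccc(O)c(CO)c1 | intermediate
4 | 2-hydroxy-5-methoxybenzaldehyde | COc1ccc(O)c(C=O)c1 | intermediate
5 | 3-iodophenol | Oc1cccc(I)c1 | starting material
6 | 3,3-dimethoxy-6-oxocyclohexa-1,4-diene-1-carbaldehyde (formyl quinone monoketal) | COC1(OC)C=CC(=O)C(C=O)=C1 | intermediate
7 | 2-(3-iodophenoxy)-3,3-dimethoxy-6-oxocyclohex-4-ene-1-carbaldehyde (Michael adduct, present as enolate; diastereomer mixture, both stereocentres lost on aromatisation) | COC1(OC)C=CC(=O)C(C=O)C1Oc1cccc(I)c1 | intermediate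
8 | 6-hydroxy-2-(3-iodophenoxy)-3-methoxybenzaldehyde | COc1ccc(O)c(C=O)c1Oc1cccc(I)c1 | intermediate
9 | catechol | Oc1ccccc1O | starting material
10 | 1-chloro-4-iodobenzene | Clc1ccc(I)cc1 | starting material
11 | 2-(4-chlorophenoxy)phenol | Oc1ccccc1Oc1ccc(Cl)cc1 | intermediate
12 | tert-butyl N-[4-(2-hydroxyphenoxy)benzyl]carbamate | CC(C)(C)OC(=O)NCc1ccc(Oc2ccccc2O)cc1 | intermediate
13 | tert-butyl N-[4-(2-hydroxy-5-iodophenoxy)benzyl]carbamate | CC(C)(C)OC(=O)NCc1ccc(Oc2cc(I)ccc2O)cc1 | intermediate
14 | tert-butyl N-[4-(5-ethenyl-2-hydroxyphenoxy)benzyl]carbamate | CC(C)(C)OC(=O)NCc1ccc(Oc2cc(C=C)ccc2O)cc1 | intermediate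
15 | B-alkyl-9-BBN adduct of 14 (boron on the terminal carbon) | CC(C)(C)OC(=O)NCc1ccc(Oc2cc(CCB3C4CCCC3CCC4)ccc2O)cc1 | intermediate
16 | tert-butyl N-[4-(5-{2-[3-(2-formyl-3-hydroxy-6-methoxyphenoxy)phenyl]ethyl}-2-hydroxyphenoxy)benzyl]carbamate | CC(C)(C)OC(=O)NCc1ccc(Oc2cc(CCc3cccc(Oc4c(OC)ccc(O)c4C=O)c3)ccc2O)cc1 | intermediate
17 | 2-[3-(2-{3-[4-(aminomethyl)phenoxy]-4-hydroxyphenyl}ethyl)phenoxy]-6-hydroxy-3-methoxybenzaldehyde (free base shown) | NCc1ccc(Oc2cc(CCc3cccc(Oc4c(OC)ccc(O)c4C=O)c3)ccc2O)cc1 | intermediate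
18 | macrocyclic imine, ring A–CH=N–CH2–ring D (C=N geometry not fixed, lost on reduction) | COc1ccc(O)c2c1Oc1cccc(c1)CCc1ccc(O)c(c1)Oc1ccc(cc1)CN=C2 | intermediate
19 | macrocyclic secondary amine, ring A–CH2–NH–CH2–ring D (19-membered ring) | COc1ccc(O)c2c1Oc1cccc(c1)CCc1ccc(O)c(c1)Oc1ccc(cc1)CNC2 | intermediate
20 | N-[benzyloxy(4-(trifluoromethyl)benzoyl)amino] derivative of 19 | COc1ccc(O)c2c1Oc1cccc(c1)CCc1ccc(O)c(c1)Oc1ccc(cc1)CN(C2)N(OCc1ccccc1)C(=O)c1ccc(cc1)C(F)(F)F | intermediate
21 | isodiazene (1,1-diazene) of 19 | COc1ccc(O)c2c1Oc1cccc(c1)CCc1ccc(O)c(c1)Oc1ccc(cc1)C[N+](C2)=[N-] | intermediate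
22 | CNP0179896.0 (no stereocentre) | COc1ccc(O)c2c1Oc1cccc(c1)CCc1ccc(O)c(c1)Oc1ccc(cc1)CC2 | target

**Step count:** 10 steps in total. Longest linear sequence: 7 steps (steps 4 to 10, from catechol).

**Three steps most likely to fail**

Step 3 (proposed new step). The risks are loss of the phenol from adduct 7 instead of loss of methanol, and hydrolysis of 6 to the quinone. The fallback uses known chemistry only; it sets out from 5 and comes back at 8. 2-Fluorophenol F1 is O-methylated (MeI, K2CO3) to 2-fluoroanisole F2, which is brominated para to the methoxy group (Br2, AcOH) to give 4-bromo-2-fluoroanisole F3. Bromine–lithium exchange (n-BuLi, THF, −78 °C), B(OMe)3 and then H2O2/NaOH give 3-fluoro-4-methoxyphenol F4, which is protected (MOMCl, i-Pr2NEt) as 2-fluoro-1-methoxy-4-(methoxymethoxy)benzene F5. Lithiation between F and OMOM (n-BuLi, THF, −78 °C) and DMF give 2-fluoro-3-methoxy-6-(methoxymethoxy)benzaldehyde F6. Nucleophilic aromatic substitution of the fluoride by 5 (K2CO3, DMF, 90 °C) gives 2-(3-iodophenoxy)-3-methoxy-6-(methoxymethoxy)benzaldehyde F7, and HCl in MeOH gives 8.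

Step 9 (macrocyclisation). The risk is imine oligomers. The fallback makes the C–N bond first and closes the ring by C–C coupling; it sets out from 14 and 8 and comes back at 19. The Boc group of 14 is removed without protic acid (Me3SiOTf, 2,6-lutidine, then MeOH) to give 2-[4-(aminomethyl)phenoxy]-4-ethenylphenol F8. Intermolecular reductive amination with 8 (MeOH, then NaBH4) gives the open-chain secondary amine F9, and Boc2O gives its N-Boc derivative F10. Hydroboration (9-BBN) and an intramolecular B-alkyl Suzuki–Miyaura coupling at high dilution (PdCl2(dppf), AsPh3, Cs2CO3, DMF/THF/H2O) close the ring at the ring B–ring C bridge to give the N-Boc macrocycle F11. HCl in dioxane then gives 19.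

Step 10 (ring contraction). The risks are interference by the two free phenols and isomerisation of the isodiazene to a hydrazone. The fallback is the classical nitrosamine route; it sets out from 19 and comes back at 22. tert-Butyl nitrite (THF, rt) gives the N-nitrosamine F12. Na2S2O4 in aqueous ethanolic NaOH at 60 °C reduces it to the N-amino amine F13, which under these conditions passes through isodiazene 21 and loses N2 to give 22.

**Further compounds**
F1 | step 3 | 2-fluorophenol (extra starting material) | Oc1ccccc1F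
F2 | step 3 | 2-fluoroanisole | COc1ccccc1F
F3 | step 3 | 4-bromo-2-fluoroanisole | COc1ccc(Br)cc1F
F4 | step 3 | 3-fluoro-4-methoxyphenol | COc1ccc(O)cc1F
F5 | step 3 | 2-fluoro-1-methoxy-4-(methoxymethoxy)benzene | COCOc1ccc(OC)c(F)c1
F6 | step 3 | 2-fluoro-3-methoxy-6-(methoxymethoxy)benzaldehyde | COCOc1ccc(OC)c(F)c1C=O
F7 | step 3 | 2-(3-iodophenoxy)-3-methoxy-6-(methoxymethoxy)benzaldehyde | COCOc1ccc(OC)c(Oc2cccc(I)c2)c1C=O
F8 | step 9 | 2-[4-(aminomethyl)phenoxy]-4-ethenylphenol | NCc1ccc(Oc2cc(C=C)ccc2O)cc1
F9 | step 9 | open-chain secondary amine from 8 and F8 | COc1ccc(O)c(CNCc2ccc(Oc3cc(C=C)ccc3O)cc2)c1Oc1cccc(I)c1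
F10 | step 9 | N-Boc derivative of F9 | COc1ccc(O)c(CN(Cc2ccc(Oc3cc(C=C)ccc3O)cc2)C(=O)OC(C)(C)C)c1Oc1cccc(I)c1
F11 | step 9 | N-Boc derivative of macrocyclic amine 19 | COc1ccc(O)c2c1Oc1cccc(c1)CCc1ccc(O)c(c1)Oc1ccc(cc1)CN(C2)C(=O)OC(C)(C)C
F12 | step 10 | N-nitroso derivative of 19 | COc1ccc(O)c2c1Oc1cccc(c1)CCc1ccc(O)c(c1)Oc1ccc(cc1)CN(C2)N=O
F13 | step 10 | N-amino derivative of 19 | COc1ccc(O)c2c1Oc1cccc(c1)CCc1ccc(O)c(c1)Oc1ccc(cc1)CN(C2)N
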